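(Readings and results stem from a simulated flask for an exercise, and the scatter is random.)

Start with a sum: add substrate and product at each earlier run's last reading and see what is missing.

| setting | amber | blue | red | ochre | beta | alpha | eta | delta | zeta |
|---|---|---|---|---|---|---|---|---|---|
| substrate | 5.5 mM | 14 mM | 31 mM | 10 mM | 6.0 mM | 10 mM | 5.0 mM | 40 mM | 10 mM |
| partner | 0.95 equiv | 0.95 equiv | 0.95 equiv | 0.95 equiv | 0.950 equiv | 0.950 equiv | 0.950 equiv | 0.470 equiv | 1.90 equiv |
| capture agent | 0.20 mM | 0.20 mM | 0.20 mM | 0.19 mM | 0.100 mM | 0.200 mM | 0.200 mM | 0.100 mM | 0.400 mM |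
| free catalyst | 15 mol% | 15 mol% | 15 mol% | 15 mol% | 15 mol% | 15 mol% | 25 mol% | 15 mol% | 15 mol% |
| remark | run made earlier | run made earlier | run made earlier | run made earlier |  |  |  |  |  |
| time |  |  |  |  | 5.0 h | 5.0 h | 5.0 h | 5.0 h | 5.0 h |

| run | time / h | product / % | substrate / % |
|---|---|---|---|
| amber | 0.667 | 1.5 | 98.1 |
| amber | 1.33 | 3.9 | 95.0 |
| amber | 2.00 | 6.6 | 93.0 |
| amber | 3.00 | 11.3 | 87.9 |
| amber | 4.00 | 15.7 | 84.1 |
| blue | 0.667 | 5.2 | 93.2 |
| blue | 1.33 | 12.0 | 85.9 |
| blue | 2.00 | 18.0 | 79.4 |
| blue | 3.00 | 25.2 | 71.4 |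
| blue | 4.00 | 29.3 | 65.1 |
| red | 0.250 | 2.3 | 95.5 |
| red | 0.500 | 8.3 | 88.9 |
| red | 1.00 | 16.0 | 79.8 |
| red | 2.00 | 23.2 | 66.4 |
| red | 4.00 | 30.3 | 57.3 |
| ochre | 0.667 | 3.0 | 97.0 |
| ochre | 1.33 | 8.1 | 90.5 |
| ochre | 2.00 | 13.7 | 84.8 |
| ochre | 3.00 | 20.4 | 78.0 |
| ochre | 4.00 | 26.2 | 72.0 |

(standard deviation of a reading: 0.5 percentage points)

- the flasks by amount of product, in percent of the substrate charged, highest first, at 5.0 h (beta / alpha / eta / delta / zeta)
- the amount of product, in percent of the substrate charged of the flask you put first, at 5.0 h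
- the amount of product, in percent of the substrate charged of the flask you put last, at 5.0 h



In red at 4.00 h the sum falls short by 12.4 %. Read that as substrate bound to catalyst: it comes to 82.7 % of the loading, against 1.33 % in amber, and red's product has slowed, gaining 7.2 percentage points from 1.00 h to 2.00 h and 7.1 points in the twice as long stretch after it.

Call the product reached per equivalent of partner charged, in a flask whose catalyst is bound like this, the stall yield: 31.9 % as read from red at 4.00 h.

Now reckon delta. It charges more catalyst than red, c(free catalyst) 6.00 mM, so expect the same stall by 5.0 h. By charge, partner is the limiting reagent in delta, at 0.470 equiv, so the stall yield gives 15.0 %. Amber, whose substrate lies above eta's and below beta's, already reads 15.7 % at 4.00 h with a sum of 99.8 %, so put delta last, below that reading.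

The forecast gave zeta > alpha > delta > beta > eta, with 52 % and 18.5 %, on the ground that “Rate collapses past about 3 mM product”.

The flasks give zeta > alpha > eta > beta > delta, with 45.8 % first and 16.4 % last.

    partner + free catalyst → catalyst intermediate A (k = 1.70 L mol⁻¹ min⁻¹)
    substrate + catalyst intermediate A → catalyst intermediate B (k = 3.50 L mol⁻¹ min⁻¹)
    catalyst intermediate B ⇌ free catalyst + product (K = 0.0160 M, k = 2.90 min⁻¹)
    2 catalyst intermediate B → spent catalyst (k = 31.0 L mol⁻¹ min⁻¹)
    catalyst intermediate B + capture agent → trapped intermediate (k = 0.330 L mol⁻¹ min⁻¹)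

Delta stands 1.4 points above the reckoning, and at 5.00 h it holds 84.1 % of its catalyst as spent catalyst, with 10.3 % as free catalyst. Its own stall yield comes to 34.9 %, against 31.9 % from red.

Take the neighbour of delta with 0.800 equiv of partner, more than delta and less than red, its other charges and its time as in delta: the stall yield gives 25.5 %. That flask gives 26.2 %, with 89.1 % of its catalyst as spent catalyst.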